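Its constants were chosen freely; what happens was integrated by code.

The nucleophile is the currency of this flask: it arrives through the gas, and I book where each millimole goes.

electrophile 20 mM; gas 1.8 mM (held); time 40 min

    electrophile + nucleophile → acid set free + product (k1 = 250 L mol⁻¹ min⁻¹)
    nucleophile + acid set free ⇌ protonated nucleophile, settled at all times (K2 = 1.3 × 10⁶ L mol⁻¹)
    gas ⇌ nucleophile, rate k3*(csat - [nucleophile]) (k3 = 0.60 min⁻¹, csat = 1.8 mM)
    nucleophile ⇌ dormant form (K4 = 5.0, k4 = 0.12 min⁻¹)
    nucleophile + acid set free ⇌ idle adduct, settled at all times (K5 = 28000 L mol⁻¹)

- for acid set free the idle adduct is counted in
- at the start none of nucleophile is dissolved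
- run time (flask): 40 min

* part of the electrophile that has reacted at 40 min
* share of free nucleophile in free nucleophile and protonated nucleophile together, at 40 min

Income: with dissolved nucleophile near nil, the gas pays in 1.08 mM min⁻¹. Dissolved nucleophile meets the electrophile as charged with a half-life of 0.139 min, shorter than the transfer's 1.16 min, so transfer is the rate-limiting step at the start, with the electrophile still at its charge.

First entry: one nucleophile per electrophile goes into product. Second entry: the acid set free takes another, because at a starting free level of 0.101 mM the protonated form outweighs free acid 131 to one. So my ration, the electrophile the gas can pay for each minute at two nucleophiles apiece, is 0.540 mM min⁻¹.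

Third entry: free nucleophile slows the transfer and leaks to the dormant form, and it climbs as the electrophile thins. Summed over the run, this entry costs 2.88 mM times ln(charge/left). I leave the idle adduct out of the books.

Closing: guessing 2.00 mM of electrophile left, that entry takes 6.63 mM of the 43.2 mM that the full income comes to over the run, and I get 91.4%. The free level then stands at 0.628 mM beside about 18.0 mM protonated, which gives 3.37%.

The forecast gives 90.5% (88% to 93%) and 3.3% (2.7% to 4%), holding that “each electrophile consumed costs about two nucleophiles”.

The flask gives 90.4% and 3.40%. The nearest charges of electrophile that move the first answer by 5 points are 17.7 mM and 22.0 mM. Over 20.0 min the ration buys 54.0% of the charge, and the flask has used 48.9%.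

In the neighbour flask with 50 mM of electrophile, the ration over 40 min buys 43.2% of the charge. The computed neighbour reacts 41.9%.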